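## Retrosynthetic overview
1. Ring A closes last. The C1–C10 bond forms by intramolecular aldol condensation of 1,5-diketone 29. Its methyl ketone comes from Wacker oxidation of the (E)-propenyl group (C3=C2–C1) of 28.
2. 28 is assembled from enone 19, a methyl cuprate and iodide 26. Conjugate addition sets C8, and enolate alkylation sets quaternary C9 and attaches the side chain (C13 from (R)-citronellol).
3. Ring B closes first. The C8–C9 bond forms by intramolecular aldol condensation of keto aldehyde 18.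
4. The C4 (quaternary)/C5 pair comes from an Ireland–Claisen rearrangement of ester 12, with 1,3-chirality transfer from a lactate carbinol.
5. There are three fragments: alcohol 6 (methyl (R)-lactate plus ylide 3), acid 11 (cyclopentene) and iodide 26 ((R)-citronellol).

Convention: atom labels follow halimane numbering. C4 is the quaternary ester carbon, C5 the ring-fusion CH, C10 the ring-fusion alkene carbon, C9 the quaternary carbon bearing the side chain, and C13 the side-chain stereocentre. Read this way, the target is (4S,5S,8R,9S,13R).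

## Fragment 1: allylic alcohol 6

Step 1
Reactants: 1 methyl (R)-lactate
Product: 2 methyl (2R)-2-(tert-butyldimethylsilyloxy)propanoate
Conditions: TBSCl, imidazole, CH2Cl2, 0 °C → rt
Reagents that add atoms: tert-butyldimethylsilyl chloride, CC(C)(C)[Si](C)(C)Cl
Why: Imidazole-promoted silyl ether formation masks the carbinol for the reduction and leaves the lactate stereocentre untouched.

Step 2
Reactants: 2 methyl (2R)-2-(tert-butyldimethylsilyloxy)propanoate; 3 methyl 2-(triphenyl-λ5-phosphanylidene)propanoate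
Product: 5 methyl (2E,4R)-4-(tert-butyldimethylsilyloxy)-2-methylpent-2-enoate, via silyloxy aldehyde 4 (not isolated)
Conditions: i-Bu2AlH (1.05 equiv), CH2Cl2, −78 °C; then 3, −78 °C → rt; aqueous work-up
Reagents that add atoms: ylide 3, COC(=O)C(C)=P(c1ccccc1)(c1ccccc1)c1ccccc1
Why: Partial ester reduction followed by a Wittig olefination with a stabilised α-branched ylide gives the (E)-trisubstituted enoate (>95:5), and the α-silyloxy aldehyde does not racemise because it is consumed at once.

Step 3
Reactants: 5 methyl (2E,4R)-4-(tert-butyldimethylsilyloxy)-2-methylpent-2-enoate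
Product: 6 methyl (2E,4R)-4-hydroxy-2-methylpent-2-enoate
Conditions: aq. HF (48 %), MeCN, 0 °C → rt
Reagents that add atoms: none
Why: Acidic fluoride desilylation is used instead of basic fluoride so that the γ-hydroxy enoate neither isomerises to the butenolide nor tautomerises to the γ-keto ester.

## Fragment 2: acid 11

Step 4
Reactants: 7 cyclopentene
Product: 10 methyl 5,5-dimethoxypentanoate, via hydroperoxy aldehyde 8 (not isolated), via hydroperoxy acetal 9 (not isolated)
Conditions: O3, CH2Cl2/MeOH, −78 °C; TsOH·H2O (cat.), rt; then Ac2O, Et3N, 0 °C → rt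
Reagents that add atoms: ozone, [O-][O+]=O; methanol, CO
Why: Criegee ozonolysis in methanol with terminus-differentiating work-up turns a symmetric alkene into an acetal ester in one flask, because the carbonyl oxide is trapped as a methoxy hydroperoxide, the aldehyde end is acetalised and the hydroperoxide end is dehydrated to the ester.

Step 5
Reactants: 10 methyl 5,5-dimethoxypentanoate
Product: 11 5,5-dimethoxypentanoic acid
Conditions: LiOH, THF/H2O, rt; then cold 1 M HCl to pH 4
Reagents that add atoms: lithium hydroxide, [Li+].[OH-]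
Why: Ester saponification followed by brief cold acidification to pH 4 frees the acid without opening the dimethyl acetal.

## Union 1 and ring B

Step 6
Reactants: 6 methyl (2E,4R)-4-hydroxy-2-methylpent-2-enoate; 11 5,5-dimethoxypentanoic acid
Product: 12 methyl (2E,4R)-4-(5,5-dimethoxypentanoyloxy)-2-methylpent-2-enoate
Conditions: DCC, DMAP (cat.), CH2Cl2, 0 °C → rt
Reagents that add atoms: none
Why: Steglich esterification activates only the acid, so the carbinol C–O bond is not broken and the (R) configuration is retained.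

Step 7
Reactants: 12 methyl (2E,4R)-4-(5,5-dimethoxypentanoyloxy)-2-methylpent-2-enoate
Product: 15 tert-butyldimethylsilyl (2R,3S,4E)-2-(3,3-dimethoxypropyl)-3-(methoxycarbonyl)-3-methylhex-4-enoate, via lithium enolate 13 (not isolated), via silyl ketene acetal 14 (not isolated)
Conditions: 12 and TBSCl (1.3 equiv) in THF/HMPA (4:1), −78 °C, LiN(i-Pr)2 (1.15 equiv) added slowly; → rt; then toluene, 80 °C; non-aqueous work-up
Reagents that add atoms: tert-butyldimethylsilyl chloride, CC(C)(C)[Si](C)(C)Cl
Why: In this Ireland–Claisen rearrangement, deprotonation in THF/HMPA gives the enolate with the chain cis to OLi, which is trapped at once as the (Z)-silyl ketene acetal, and the chair transition state with the carbinol methyl equatorial transfers the (R)-carbinol configuration to C4 (CO2Me equatorial and CH3 axial from the E-enoate) and C5 while creating the (E)-propenyl group.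

Step 8
Reactants: 15 tert-butyldimethylsilyl (2R,3S,4E)-2-(3,3-dimethoxypropyl)-3-(methoxycarbonyl)-3-methylhex-4-enoate
Product: 17 methyl (2S,3E)-2-[(4R)-7,7-dimethoxy-3-oxoheptan-4-yl]-2-methylpent-3-enoate, via acid chloride 16 (not isolated)
Conditions: (COCl)2, DMF (cat.), CH2Cl2, 0 °C → rt, concentrate; EtMgBr (1.05 equiv), Fe(acac)3 (3 mol %), THF, −78 °C
Reagents that add atoms: ethylmagnesium bromide, CC[Mg]Br
Why: The silyl ester is converted to the acid chloride without releasing HCl, so the acetal survives, and the iron-catalysed acylation of the Grignard reagent is fast enough at −78 °C to stop at the ketone and spare the hindered methyl ester and C5.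

Step 9
Reactants: 17 methyl (2S,3E)-2-[(4R)-7,7-dimethoxy-3-oxoheptan-4-yl]-2-methylpent-3-enoate
Product: 19 methyl (2S,3E)-2-methyl-2-[(1R)-3-methyl-2-oxocyclohex-3-en-1-yl]pent-3-enoate, via keto aldehyde 18 (not isolated)
Conditions: TsOH·H2O (cat.), THF/H2O, rt; then piperidine/AcOH (cat.), toluene, 70 °C
Reagents that add atoms: none
Why: Acetal hydrolysis followed by intramolecular aldol condensation closes ring B, because attack of C9 on the C8 aldehyde is the only closure that gives an unstrained ring, and the weak amine/acid catalyst does not epimerise the shielded C5–H.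

## Fragment 3: iodide 26

Step 10
Reactants: 20 (R)-citronellol
Product: 21 tert-butyl{[(3R)-3,7-dimethyloct-6-en-1-yl]oxy}diphenylsilane
Conditions: TBDPSCl, imidazole, CH2Cl2, rt
Reagents that add atoms: tert-butyldiphenylsilyl chloride, CC(C)(C)[Si](Cl)(c1ccccc1)c1ccccc1
Why: Silyl ether formation with TBDPS gives a group that tolerates ozone, chlorite, iodine radicals, enolates and the acidic Wacker medium, and C13 is taken unchanged from the chiral pool.

Step 11
Reactants: 21 tert-butyl{[(3R)-3,7-dimethyloct-6-en-1-yl]oxy}diphenylsilane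
Product: 23 (4R)-6-(tert-butyldiphenylsilyloxy)-4-methylhexanal, via secondary ozonide 22 (not isolated)
Conditions: O3, CH2Cl2, −78 °C; then Me2S, → rt
Reagents that add atoms: ozone, [O-][O+]=O
Why: Ozonolysis with reductive work-up cleaves the only alkene and does not touch the remote stereocentre.

Step 12
Reactants: 23 (4R)-6-(tert-butyldiphenylsilyloxy)-4-methylhexanal
Product: 24 (4R)-6-(tert-butyldiphenylsilyloxy)-4-methylhexanoic acid
Conditions: NaClO2, NaH2PO4, 2-methylbut-2-ene, t-BuOH/H2O, rt
Reagents that add atoms: sodium chlorite, [Na+].[O-]Cl=O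
Why: Pinnick oxidation converts the aldehyde to the acid under buffered conditions that leave the silyl ether intact.

Step 13
Reactants: 24 (4R)-6-(tert-butyldiphenylsilyloxy)-4-methylhexanoic acid
Product: 26 tert-butyl{[(3S)-5-iodo-3-methylpentyl]oxy}diphenylsilane, via acyl hypoiodite 25 (not isolated)
Conditions: PhI(OAc)2, I2, cyclohexane, tungsten lamp, reflux
Reagents that add atoms: iodine, II
Why: This Hunsdiecker-type iododecarboxylation removes the surplus carbon as CO2 through homolysis of the acyl hypoiodite, and the descriptor changes to S only because iodine reorders the CIP priorities.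

## Union 2, ring A and end game

Step 14
Reactants: 19 methyl (2S,3E)-2-methyl-2-[(1R)-3-methyl-2-oxocyclohex-3-en-1-yl]pent-3-enoate; 26 tert-butyl{[(3S)-5-iodo-3-methylpentyl]oxy}diphenylsilane
Product: 28 methyl (2S,3E)-2-{(1R,3S,4R)-3-[(3R)-5-(tert-butyldiphenylsilyloxy)-3-methylpentyl]-3,4-dimethyl-2-oxocyclohexyl}-2-methylpent-3-enoate, via lithium enolate 27 (not isolated)
Conditions: MeLi (2.4 equiv), CuI (1.2 equiv), Et2O, 0 °C; 19, −40 → 0 °C; then 26 (1.5 equiv), THF/HMPA, 0 °C → rt
Reagents that add atoms: lithium dimethylcuprate, [Li+].C[Cu-]C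
Why: In this three-component coupling (Gilman conjugate addition, then enolate alkylation) the bulky C5 substituent sits pseudo-equatorial, so the cuprate attacks C8 axially and cis to it, and the tetrasubstituted enolate, whose C8 methyl is pseudo-axial to avoid A1,2 strain, is alkylated at C9 on the opposite face, which leaves the two ring methyls cis and the side chain trans to them.

Step 15
Reactants: 28 methyl (2S,3E)-2-{(1R,3S,4R)-3-[(3R)-5-(tert-butyldiphenylsilyloxy)-3-methylpentyl]-3,4-dimethyl-2-oxocyclohexyl}-2-methylpent-3-enoate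
Product: 29 methyl (2S)-2-{(1R,3S,4R)-3-[(3R)-5-(tert-butyldiphenylsilyloxy)-3-methylpentyl]-3,4-dimethyl-2-oxocyclohexyl}-2-methyl-4-oxopentanoate
Conditions: Pd(OAc)2 (5 mol %), 1,4-benzoquinone (1.1 equiv), aq. HBF4, DMA/MeCN/H2O, rt
Reagents that add atoms: water, O
Why: In this Wacker–Tsuji oxidation of an internal alkene by divalent palladium, water attacks C2 because it is distal to the quaternary carbon and γ to the ester, which is the usual course from a β,γ-unsaturated ester to a γ-keto ester.

Step 16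
Reactants: 29 methyl (2S)-2-{(1R,3S,4R)-3-[(3R)-5-(tert-butyldiphenylsilyloxy)-3-methylpentyl]-3,4-dimethyl-2-oxocyclohexyl}-2-methyl-4-oxopentanoate
Product: 31 methyl (1S,5S,6R,8aS)-5-[(3R)-5-(tert-butyldiphenylsilyloxy)-3-methylpentyl]-1,5,6-trimethyl-3-oxo-1,2,3,5,6,7,8,8a-octahydronaphthalene-1-carboxylate, via ketol 30 (not isolated)
Conditions: NaOMe (0.5 equiv), MeOH, 0 → 45 °C
Reagents that add atoms: none
Why: This intramolecular aldol condensation (the closing half of a Robinson annulation) succeeds because only the C1 methyl enolate reaches a carbonyl through a six-membered transition state, E1cB loss of water gives the C1=C10 enone, methoxide is degenerate towards the methyl ester, and C5 holds its configuration because its axial hydrogen is shielded by the axial side chain on C9.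

Step 17
Reactants: 31 methyl (1S,5S,6R,8aS)-5-[(3R)-5-(tert-butyldiphenylsilyloxy)-3-methylpentyl]-1,5,6-trimethyl-3-oxo-1,2,3,5,6,7,8,8a-octahydronaphthalene-1-carboxylate
Product: 32 methyl (1S,5S,6R,8aS)-5-[(3R)-5-hydroxy-3-methylpentyl]-1,5,6-trimethyl-3-oxo-1,2,3,5,6,7,8,8a-octahydronaphthalene-1-carboxylate (CNP0157174.1)
Conditions: HF·pyridine, THF, 0 °C → rt
Reagents that add atoms: none
Why: Non-basic fluoride desilylation frees the primary alcohol without enolising the enone, so no stereocentre is touched.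

## Compound list
1 | methyl (R)-lactate | C[C@@H](O)C(=O)OC | starting material
2 | methyl (2R)-2-(tert-butyldimethylsilyloxy)propanoate | C[C@@H](O[Si](C)(C)C(C)(C)C)C(=O)OC | intermediate
3 | methyl 2-(triphenyl-λ5-phosphanylidene)propanoate | COC(=O)C(C)=P(c1ccccc1)(c1ccccc1)c1ccccc1 | starting material
4 | (2R)-2-(tert-butyldimethylsilyloxy)propanal | C[C@@H](O[Si](C)(C)C(C)(C)C)C=O | intermediate
5 | methyl (2E,4R)-4-(tert-butyldimethylsilyloxy)-2-methylpent-2-enoate | C[C@@H](O[Si](C)(C)C(C)(C)C)/C=C(\C)C(=O)OC | intermediate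
6 | methyl (2E,4R)-4-hydroxy-2-methylpent-2-enoate | C[C@@H](O)/C=C(\C)C(=O)OC | intermediate
7 | cyclopentene | C1=CCCC1 | starting material
8 | 5-hydroperoxy-5-methoxypentanal | COC(CCCC=O)OO | intermediate
9 | 1-hydroperoxy-1,5,5-trimethoxypentane | COC(CCCC(OC)OC)OO | intermediate
10 | methyl 5,5-dimethoxypentanoate | COC(=O)CCCC(OC)OC | intermediate
11 | 5,5-dimethoxypentanoic acid | COC(CCCC(=O)O)OC | intermediate
12 | methyl (2E,4R)-4-(5,5-dimethoxypentanoyloxy)-2-methylpent-2-enoate | COC(OC)CCCC(=O)O[C@H](C)/C=C(\C)C(=O)OC | intermediate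
13 | lithium enolate of 12 (alkyl chain cis to OLi) | [Li+].COC(OC)CC/C=C(\[O-])O[C@H](C)/C=C(\C)C(=O)OC | intermediate
14 | (Z)-O-tert-butyldimethylsilyl ketene acetal of 12 | COC(OC)CC/C=C(\O[Si](C)(C)C(C)(C)C)O[C@H](C)/C=C(\C)C(=O)OC | intermediate
15 | tert-butyldimethylsilyl (2R,3S,4E)-2-(3,3-dimethoxypropyl)-3-(methoxycarbonyl)-3-methylhex-4-enoate | COC(=O)[C@@]([C@@H](CCC(OC)OC)C(=O)O[Si](C)(C)C(C)(C)C)(C)/C=C/C | intermediate
16 | methyl (2S,3E)-2-[(2R)-1-chloro-5,5-dimethoxy-1-oxopentan-2-yl]-2-methylpent-3-enoate (acid chloride) | COC(=O)[C@@]([C@@H](CCC(OC)OC)C(=O)Cl)(C)/C=C/C | intermediate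
17 | methyl (2S,3E)-2-[(4R)-7,7-dimethoxy-3-oxoheptan-4-yl]-2-methylpent-3-enoate | COC(=O)[C@@]([C@@H](CCC(OC)OC)C(=O)CC)(C)/C=C/C | intermediate
18 | methyl (2S,3E)-2-[(4R)-1,5-dioxoheptan-4-yl]-2-methylpent-3-enoate | COC(=O)[C@@]([C@@H](CCC=O)C(=O)CC)(C)/C=C/C | intermediate
19 | methyl (2S,3E)-2-methyl-2-[(1R)-3-methyl-2-oxocyclohex-3-en-1-yl]pent-3-enoate | COC(=O)[C@@]([C@H]1CCC=C(C)C1=O)(C)/C=C/C | intermediate
20 | (R)-citronellol, (3R)-3,7-dimethyloct-6-en-1-ol | CC(C)=CCC[C@@H](C)CCO | starting material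
21 | tert-butyl{[(3R)-3,7-dimethyloct-6-en-1-yl]oxy}diphenylsilane | CC(C)=CCC[C@@H](C)CCO[Si](c1ccccc1)(c1ccccc1)C(C)(C)C | intermediate
22 | secondary ozonide of 21 (3,3-dimethyl-5-alkyl-1,2,4-trioxolane, ring carbon unassigned) | CC1(C)OOC(CC[C@@H](C)CCO[Si](c2ccccc2)(c2ccccc2)C(C)(C)C)O1 | intermediate
23 | (4R)-6-(tert-butyldiphenylsilyloxy)-4-methylhexanal | O=CCC[C@@H](C)CCO[Si](c1ccccc1)(c1ccccc1)C(C)(C)C | intermediate
24 | (4R)-6-(tert-butyldiphenylsilyloxy)-4-methylhexanoic acid | OC(=O)CC[C@@H](C)CCO[Si](c1ccccc1)(c1ccccc1)C(C)(C)C | intermediate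
25 | acyl hypoiodite of 24 | IOC(=O)CC[C@@H](C)CCO[Si](c1ccccc1)(c1ccccc1)C(C)(C)C | intermediate
26 | tert-butyl{[(3S)-5-iodo-3-methylpentyl]oxy}diphenylsilane | ICC[C@@H](C)CCO[Si](c1ccccc1)(c1ccccc1)C(C)(C)C | intermediate
27 | lithium enolate from methyl addition to 19 (C9=C10 enolate, C8 methyl cis to the C5 substituent) | [Li+].COC(=O)[C@@]([C@H]1CC[C@@H](C)C(C)=C1[O-])(C)/C=C/C | intermediate
28 | methyl (2S,3E)-2-{(1R,3S,4R)-3-[(3R)-5-(tert-butyldiphenylsilyloxy)-3-methylpentyl]-3,4-dimethyl-2-oxocyclohexyl}-2-methylpent-3-enoate | COC(=O)[C@@]([C@H]1CC[C@@H](C)[C@](C)(CC[C@@H](C)CCO[Si](c2ccccc2)(c2ccccc2)C(C)(C)C)C1=O)(C)/C=C/C | intermediate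
29 | methyl (2S)-2-{(1R,3S,4R)-3-[(3R)-5-(tert-butyldiphenylsilyloxy)-3-methylpentyl]-3,4-dimethyl-2-oxocyclohexyl}-2-methyl-4-oxopentanoate | COC(=O)[C@@]([C@H]1CC[C@@H](C)[C@](C)(CC[C@@H](C)CCO[Si](c2ccccc2)(c2ccccc2)C(C)(C)C)C1=O)(C)CC(C)=O | intermediate
30 | bicyclic ketol (C10 tertiary alcohol, carbinol configuration unassigned) | COC(=O)[C@@]1(C)CC(=O)CC2(O)[C@@H]1CC[C@@H](C)[C@]2(C)CC[C@@H](C)CCO[Si](c3ccccc3)(c3ccccc3)C(C)(C)C | intermediate
31 | TBDPS ether of the target | COC(=O)[C@@]1(C)CC(=O)C=C2[C@@H]1CC[C@@H](C)[C@]2(C)CC[C@@H](C)CCO[Si](c3ccccc3)(c3ccccc3)C(C)(C)C | intermediate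
32 | methyl (1S,5S,6R,8aS)-5-[(3R)-5-hydroxy-3-methylpentyl]-1,5,6-trimethyl-3-oxo-1,2,3,5,6,7,8,8a-octahydronaphthalene-1-carboxylate | COC(=O)[C@@]1(C)CC(=O)C=C2[C@@H]1CC[C@@H](C)[C@]2(C)CC[C@@H](C)CCO | target

## Step count and risks
Total step count: 17.
Longest linear sequence: 11 (steps 1, 2, 3, 6, 7, 8, 9, 14, 15, 16, 17).

**Risk 1, step 7.** The ester enolate may add to the enoate, within the molecule or between molecules, before it is silylated. The rearrangement onto an ester-bearing, fully substituted terminus is also slow.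

The fallback sets out from 6 and 11 and comes back at 17. It carries the acceptor as a carboxylate.
- Saponify 6 with LiOH to (2E,4R)-4-hydroxy-2-methylpent-2-enoic acid F1.
- Convert 11 with 1-chloro-N,N,2-trimethylprop-1-en-1-amine into 5,5-dimethoxypentanoyl chloride F2.
- Acylate F1 with F2 in pyridine to the acyloxy enoic acid F3.
- Treat F3 with 2.2 equiv LiN(i-Pr)2 and TBSCl in THF/HMPA. Only the unreactive lithium carboxylate is present while the enolate exists.
- Heat to obtain the bis(silyl) succinate F4.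
- (COCl)2 with catalytic DMF closes F4 to the succinic anhydride F5.
- EtMgBr at −78 °C opens the carbonyl remote from the quaternary carbon to the keto acid F6.
- MeI/K2CO3 then gives 17.

**Risk 2, step 14.** Alkylation of a hindered tetrasubstituted enolate with an unactivated primary iodide may be slow. Proton transfer or attack on the neighbouring ester could then compete.

The fallback sets out from 19 and 26 and comes back at 28. It replaces the alkylation by an aldol reaction and a deoxygenation.
- Kornblum oxidation of 26 (DMSO, NaHCO3) gives (3S)-5-(tert-butyldiphenylsilyloxy)-3-methylpentanal F7.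
- Me2CuLi/TMSCl on 19 gives the trimethylsilyl enol ether F8.
- A BF3·OEt2-mediated Mukaiyama aldol reaction of F8 with F7 attacks the same face, anti to the C8 methyl, and gives the β-hydroxy ketone F9.
- 1,1'-Thiocarbonyldiimidazole converts F9 into the imidazolyl thiocarbonate F10.
- Bu3SnH/AIBN at high stannane concentration, which outruns 1,2-acyl migration, gives 28.

**Risk 3, step 16.** The C10 ketone lies between a quaternary carbon and a neopentyl-type carbon. Forcing conditions invite retro-Michael cleavage, Dieckmann closure onto the ester, or epimerisation at C5.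

The fallback sets out from 29 and comes back at 31. It closes the ring by an irreversible olefination.
- Kinetic deprotonation of the methyl ketone with LiN(i-Pr)2 at −78 °C, followed by ClP(O)(OEt)2, gives the terminal enol phosphate F11.
- A second equivalent of LiN(i-Pr)2 triggers the 1,3-phosphorus shift to the β-keto phosphonate F12.
- An intramolecular Horner–Wadsworth–Emmons reaction (LiCl, DBU, MeCN) forms C1=C10 and gives 31.

## Further compounds
F1 | step 7 | (2E,4R)-4-hydroxy-2-methylpent-2-enoic acid | C[C@@H](O)/C=C(\C)C(=O)O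
F2 | step 7 | 5,5-dimethoxypentanoyl chloride | COC(OC)CCCC(=O)Cl
F3 | step 7 | (2E,4R)-4-(5,5-dimethoxypentanoyloxy)-2-methylpent-2-enoic acid | COC(OC)CCCC(=O)O[C@H](C)/C=C(\C)C(=O)O
F4 | step 7 | bis(tert-butyldimethylsilyl) (2S,3R)-3-(3,3-dimethoxypropyl)-2-methyl-2-[(E)-prop-1-enyl]butanedioate | CC(C)(C)[Si](C)(C)OC(=O)[C@@]([C@@H](CCC(OC)OC)C(=O)O[Si](C)(C)C(C)(C)C)(C)/C=C/C
F5 | step 7 | (3S,4R)-4-(3,3-dimethoxypropyl)-3-methyl-3-[(E)-prop-1-enyl]oxolane-2,5-dione | O=C1OC(=O)[C@H](CCC(OC)OC)[C@]1(C)/C=C/C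
F6 | step 7 | (2S,3E)-2-[(4R)-7,7-dimethoxy-3-oxoheptan-4-yl]-2-methylpent-3-enoic acid | OC(=O)[C@@]([C@@H](CCC(OC)OC)C(=O)CC)(C)/C=C/C
F7 | step 14 | (3S)-5-(tert-butyldiphenylsilyloxy)-3-methylpentanal | O=CC[C@@H](C)CCO[Si](c1ccccc1)(c1ccccc1)C(C)(C)C
F8 | step 14 | trimethylsilyl enol ether of the methyl adduct of 19 | COC(=O)[C@@]([C@H]1CC[C@@H](C)C(C)=C1O[Si](C)(C)C)(C)/C=C/C
F9 | step 14 | C11-hydroxy analogue of 28 (carbinol configuration unassigned) | COC(=O)[C@@]([C@H]1CC[C@@H](C)[C@](C)(C(O)C[C@@H](C)CCO[Si](c2ccccc2)(c2ccccc2)C(C)(C)C)C1=O)(C)/C=C/C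
F10 | step 14 | O-(imidazol-1-ylthiocarbonyl) derivative of F9 | COC(=O)[C@@]([C@H]1CC[C@@H](C)[C@](C)(C(OC(=S)n2ccnc2)C[C@@H](C)CCO[Si](c2ccccc2)(c2ccccc2)C(C)(C)C)C1=O)(C)/C=C/C
F11 | step 16 | terminal diethyl enol phosphate of 29 | COC(=O)[C@@]([C@H]1CC[C@@H](C)[C@](C)(CC[C@@H](C)CCO[Si](c2ccccc2)(c2ccccc2)C(C)(C)C)C1=O)(C)CC(=C)OP(=O)(OCC)OCC
F12 | step 16 | diethyl β-keto phosphonate derived from 29 | COC(=O)[C@@]([C@H]1CC[C@@H](C)[C@](C)(CC[C@@H](C)CCO[Si](c2ccccc2)(c2ccccc2)C(C)(C)C)C1=O)(C)CC(=O)CP(=O)(OCC)OCC
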